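## Retrosynthetic overview

1. The tertiary alcohol is installed last, by Markovnikov hydration of the isopropenyl tricycle.
2. The bicyclo[3.2.1]octane and then the fused cyclopentane are closed in one oxidative 5-exo/5-exo radical cascade from a dearomatised 2-acyl-4-methyl-4,6-diprenylcyclohexane-1,3,5-trione.
3. That six-membered carbocycle is assembled convergently from an ester enolate (two ring carbons plus one prenyl group) and a chiral 3-methyl-3-prenylpyran-2,4-dione (enol-lactone opening, then Claisen ring closure).
4. The quaternary stereocentre of the pyrandione, which fixes the absolute configuration of the whole tricycle, is set by a palladium-catalysed enantioselective dearomative C-prenylation of a 4-hydroxy-2-pyranone.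
5. Small pieces: the pyranone from 3-methylbutan-2-one and methylmalonic acid; the ester by Johnson–Claisen rearrangement; the prenyl carbonate from prenol. Ring order: pyranone (temporary), cyclohexanetrione, bicyclo[3.2.1]octane, cyclopentane.

In step 5, whichever ligand enantiomer proves to deliver the (3S) pyrandione 10 is used.

## Route

Step 1
Reactants: 1 3-methylbutan-2-one
Product: 3 trimethyl[(3-methylbut-1-en-2-yl)oxy]silane, via lithium enolate 2 (not isolated)
Conditions: lithium diisopropylamide (LDA, 1.05 equiv), THF, −78 °C; TMSCl, −78 °C to rt; distil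
Reagents that add atoms: chlorotrimethylsilane, C[Si](C)(C)Cl
Why: Kinetic deprotonation by the hindered amide occurs at the methyl group and O-silylation traps the less substituted enolate (silyl enol ether formation).

Step 2
Reactants: 4 2-methylpropanedioic acid
Product: 5 2-methylpropanedioyl dichloride
Conditions: SOCl2 (3 equiv), DMF (cat.), 50 °C; distil under reduced pressure
Reagents that add atoms: thionyl chloride, O=S(Cl)Cl
Why: Standard acyl chloride formation from a carboxylic acid; the product is used freshly distilled.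

Step 3
Reactants: 3 trimethyl[(3-methylbut-1-en-2-yl)oxy]silane; 5 2-methylpropanedioyl dichloride
Product: 7 4-hydroxy-3-methyl-6-(propan-2-yl)-2H-pyran-2-one, via diketo acyl chloride 6 (not isolated)
Conditions: Et2O, −78 °C to rt, 16 h; recrystallise
Reagents that add atoms: none
Why: Effenberger pyranone synthesis: C-acylation of the silyl enol ether by one acyl chloride, then lactonisation of the enol oxygen on the second acyl chloride and tautomerisation to the 4-hydroxy-2-pyranone.

Step 4
Reactants: 8 3-methylbut-2-en-1-ol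
Product: 9 methyl 3-methylbut-2-en-1-yl carbonate
Conditions: ClCO2Me (1.2 equiv), pyridine (1.5 equiv), CH2Cl2, 0 °C
Reagents that add atoms: methyl chloroformate, COC(=O)Cl
Why: O-acylation of the primary allylic alcohol (carbonate formation) gives the ionisable allyl donor.

Step 5
Reactants: 7 4-hydroxy-3-methyl-6-(propan-2-yl)-2H-pyran-2-one; 9 methyl 3-methylbut-2-en-1-yl carbonate
Product: 10 (3S)-3-methyl-3-(3-methylbut-2-en-1-yl)-6-(propan-2-yl)-2H-pyran-2,4(3H)-dione
Conditions: Pd2(dba)3·CHCl3 (2.5 mol %), DACH-phenyl Trost ligand (7.5 mol %, the enantiomer that gives the drawn configuration of 10), 7 (1.1 equiv), CH2Cl2, 0 °C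
Reagents that add atoms: none
Why: Proposed new method: enantioselective, linear-selective dearomative C-3 prenylation of a 3-substituted 4-hydroxy-2-pyranone; zerovalent palladium ionises the carbonate to a cationic prenyl–palladium complex and methoxide, which deprotonates the acidic pyranone, and the planar pyranonate attacks the unsubstituted allyl terminus through C-3 from outside the metal (O-allylation is reversible under the catalysis, and attack at the dimethyl terminus would create two adjacent quaternary carbons), while the chiral pocket distinguishes the lactone flank from the isopropyl-bearing enone flank and so sets the (3S) quaternary centre; closest known reaction type: Tsuji–Trost asymmetric allylic alkylation of planar cyclic enolates (azlactones, cyclic β-keto esters, naphthols) and the racemic palladium-catalysed C-3 allylation of 4-hydroxy-2-pyranones and 4-hydroxycoumarins.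

Step 6
Reactants: 11 2-methylbut-3-en-2-ol; 12 1,1,1-trimethoxyethane
Product: 15 methyl 5-methylhex-4-enoate, via mixed orthoester 13 (not isolated), via ketene acetal 14 (not isolated)
Conditions: 12 (4 equiv), EtCO2H (5 mol %), 130 °C, MeOH distilled off
Reagents that add atoms: none
Why: Johnson–Claisen rearrangement: alcohol exchange on the orthoester, loss of methanol to the ketene acetal and [3,3] shift give the γ,δ-unsaturated ester with the trisubstituted alkene.

Step 7
Reactants: 15 methyl 5-methylhex-4-enoate; 10 (3S)-3-methyl-3-(3-methylbut-2-en-1-yl)-6-(propan-2-yl)-2H-pyran-2,4(3H)-dione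
Product: 18 (4S)-3-hydroxy-4-methyl-4,6-bis(3-methylbut-2-en-1-yl)-2-(2-methylpropanoyl)cyclohex-2-ene-1,5-dione, via lithium ester enolate 16 (not isolated), via triketo ester 17 (not isolated)
Conditions: LDA (2.1 equiv), 15 (2.1 equiv), THF, −78 °C; 10, −78 to 0 °C; MeOH, 50 °C; 1 M HCl
Reagents that add atoms: none
Why: The ester enolate is C-acylated at the enol-lactone carbonyl C-2 (Fujimoto–Belleau-type opening), which releases the 1,3-diketone as its enolate, and in methanol the diketone carbon closes the six-membered ring on the methyl ester (Claisen/Dieckmann condensation) because the acyl-trione anion is the thermodynamic sink; the quaternary centre is untouched and C-6 stays enolisable.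

Step 8
Reactants: 18 (4S)-3-hydroxy-4-methyl-4,6-bis(3-methylbut-2-en-1-yl)-2-(2-methylpropanoyl)cyclohex-2-ene-1,5-dione
Product: 19 (1S,3S,5S,7S)-8-hydroxy-4,4,7-trimethyl-9-(2-methylpropanoyl)-3-(prop-1-en-2-yl)tricyclo[5.3.1.0(1,5)]undec-8-ene-10,11-dione
Conditions: Mn(OAc)3·2H2O (2.2 equiv), Cu(OAc)2·H2O (1 equiv, re-oxidised by Mn(OAc)3), degassed AcOH, rt, 2 h; preparative HPLC
Reagents that add atoms: none
Why: Oxidative radical cyclisation with trivalent manganese (Snider type), the cascade used for the racemic ialibinones: the enol radical closes 5-exo onto the C-4 prenyl group to give the bicyclo[3.2.1]octane (C-1 and C-5 are dictated by C-7, since the bridge can only form cis and only the exo radical can continue), the tertiary radical closes 5-exo onto the second prenyl group, and divalent copper oxidises the final radical to the isopropenyl group; C-3 is formed without control (about 1:1, as I recall from the racemic series) and the (3S) epimer is isolated by HPLC.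

Step 9
Reactants: 19 (1S,3S,5S,7S)-8-hydroxy-4,4,7-trimethyl-9-(2-methylpropanoyl)-3-(prop-1-en-2-yl)tricyclo[5.3.1.0(1,5)]undec-8-ene-10,11-dione
Product: 21 (1S,3R,5S,7S)-8-hydroxy-3-(2-hydroxypropan-2-yl)-4,4,7-trimethyl-9-(2-methylpropanoyl)tricyclo[5.3.1.0(1,5)]undec-8-ene-10,11-dione, via tertiary hydroperoxide 20 (not isolated)
Conditions: Co(acac)2 (20 mol %), PhSiH3 (2.5 equiv), O2 (1 atm), i-PrOH, rt
Reagents that add atoms: dioxygen, O=O
Why: Mukaiyama hydration: hydrogen-atom transfer from the cobalt hydride to the 1,1-disubstituted alkene gives the tertiary radical, which is trapped by O2 and reduced in situ to the alcohol (Markovnikov); C-3 is not touched (its descriptor changes from S to R only through the priority rules) and the enolised trione is not a hydrogen-atom acceptor.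

## Compound list

1 | 3-methylbutan-2-one | CC(C)C(C)=O | starting material
2 | lithium 3-methylbut-1-en-2-olate | [Li+].[O-]C(=C)C(C)C | intermediate
3 | trimethyl[(3-methylbut-1-en-2-yl)oxy]silane | CC(C)C(=C)O[Si](C)(C)C | intermediate
4 | 2-methylpropanedioic acid (methylmalonic acid) | CC(C(=O)O)C(=O)O | starting material
5 | 2-methylpropanedioyl dichloride | CC(C(=O)Cl)C(=O)Cl | intermediate
6 | 2,6-dimethyl-3,5-dioxoheptanoyl chloride | CC(C)C(=O)CC(=O)C(C)C(=O)Cl | intermediate
7 | 4-hydroxy-3-methyl-6-(propan-2-yl)-2H-pyran-2-one | CC(C)C1=CC(O)=C(C)C(=O)O1 | intermediate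
8 | 3-methylbut-2-en-1-ol (prenol) | CC(C)=CCO | starting material
9 | methyl 3-methylbut-2-en-1-yl carbonate | COC(=O)OCC=C(C)C | intermediate
10 | (3S)-3-methyl-3-(3-methylbut-2-en-1-yl)-6-(propan-2-yl)-2H-pyran-2,4(3H)-dione | CC(C)C1=CC(=O)[C@](C)(CC=C(C)C)C(=O)O1 | intermediate
11 | 2-methylbut-3-en-2-ol | CC(C)(O)C=C | starting material
12 | 1,1,1-trimethoxyethane (trimethyl orthoacetate) | CC(OC)(OC)OC | starting material
13 | 3-(1,1-dimethoxyethoxy)-3-methylbut-1-ene | CC(OC)(OC)OC(C)(C)C=C | intermediate
14 | 3-[(1-methoxyethenyl)oxy]-3-methylbut-1-ene | COC(=C)OC(C)(C)C=C | intermediate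
15 | methyl 5-methylhex-4-enoate | COC(=O)CCC=C(C)C | intermediate
16 | lithium 1-methoxy-5-methylhexa-1,4-dien-1-olate | [Li+].[O-]C(OC)=CCC=C(C)C | intermediate
17 | methyl (4S)-4,8-dimethyl-2,4-bis(3-methylbut-2-en-1-yl)-3,5,7-trioxononanoate (C-2 epimers) | COC(=O)C(CC=C(C)C)C(=O)[C@@](C)(CC=C(C)C)C(=O)CC(=O)C(C)C | intermediate
18 | (4S)-3-hydroxy-4-methyl-4,6-bis(3-methylbut-2-en-1-yl)-2-(2-methylpropanoyl)cyclohex-2-ene-1,5-dione (enol tautomers, C-6 enolisable) | CC(C)C(=O)C1=C(O)[C@](C)(CC=C(C)C)C(=O)C(CC=C(C)C)C1=O | intermediate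
19 | (1S,3S,5S,7S)-8-hydroxy-4,4,7-trimethyl-9-(2-methylpropanoyl)-3-(prop-1-en-2-yl)tricyclo[5.3.1.0(1,5)]undec-8-ene-10,11-dione | CC(C)C(=O)C1=C(O)[C@]2(C)C[C@H]3C(C)(C)[C@H](C(C)=C)C[C@@]3(C1=O)C2=O | intermediate
20 | (1S,3R,5S,7S)-3-(2-hydroperoxypropan-2-yl)-8-hydroxy-4,4,7-trimethyl-9-(2-methylpropanoyl)tricyclo[5.3.1.0(1,5)]undec-8-ene-10,11-dione | CC(C)C(=O)C1=C(O)[C@]2(C)C[C@H]3C(C)(C)[C@H](C(C)(C)OO)C[C@@]3(C1=O)C2=O | intermediate
21 | (1S,3R,5S,7S)-8-hydroxy-3-(2-hydroxypropan-2-yl)-4,4,7-trimethyl-9-(2-methylpropanoyl)tricyclo[5.3.1.0(1,5)]undec-8-ene-10,11-dione | CC(C)C(=O)C1=C(O)[C@]2(C)C[C@H]3C(C)(C)[C@H](C(C)(C)O)C[C@@]3(C1=O)C2=O | target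

## Step count and risks

Total step count: 9. Longest linear sequence: 6 (steps 1, 3, 5, 7, 8, 9).

The three steps most likely to fail:

**Step 5 (the proposed new reaction).** The risks are low enantioselectivity, erosion of ee by re-ionisation of the product, and O- or branched alkylation. The fallback sets out from 7 (with 9) and comes back at 10. Achiral Pd(PPh3)4 in THF at rt (the established racemic palladium-catalysed C-3 allylation of 4-hydroxy-2-pyranones) gives racemic 3-methyl-3-(3-methylbut-2-en-1-yl)-6-(propan-2-yl)-2H-pyran-2,4(3H)-dione F1. Preparative SFC on a chiral stationary phase then separates 10 from the (3R) enantiomer F2, which is discarded.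

**Step 7 (union and ring closure).** The risks are attack of the ester enolate at C-6 or C-4 of 10 instead of C-2, and a sluggish Claisen closure of 17. The fallback sets out from 10 and comes back at 18, building the ring stepwise and adding the second prenyl group last.
- NaOMe in MeOH at 0 °C opens the enol lactone to methyl (2S)-2,6-dimethyl-2-(3-methylbut-2-en-1-yl)-3,5-dioxoheptanoate F3.
- MgCl2, pyridine and acetyl chloride C-acetylate the diketone to methyl (2S)-4-acetyl-2,6-dimethyl-2-(3-methylbut-2-en-1-yl)-3,5-dioxoheptanoate F4.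
- LDA (2.2 equiv, THF, −78 to 0 °C) closes the ring by Dieckmann condensation of the acetyl methyl group on the ester, giving (4S)-3-hydroxy-4-methyl-4-(3-methylbut-2-en-1-yl)-2-(2-methylpropanoyl)cyclohex-2-ene-1,5-dione F5.
- Prenyl bromide with NaOMe in MeOH at 0 °C C-alkylates C-6 to give 18.

**Step 8 (radical cascade).** The yield is expected to be moderate (roughly a third in the racemic series, as I recall), and C-3 is not controlled, so half of the tricycle is lost on separation. The fallback sets out from the unseparated cascade product, 19 together with its (3R) epimer, (1S,3R,5S,7S)-8-hydroxy-4,4,7-trimethyl-9-(2-methylpropanoyl)-3-(prop-1-en-2-yl)tricyclo[5.3.1.0(1,5)]undec-8-ene-10,11-dione F6, and comes back at 21, so step 9 is not needed. It is untested on this skeleton.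
- TsOH·H2O (20 mol %) in toluene at 60 °C protonates the isopropenyl group to the tertiary cation.
- Only the (3S) cation has the C-10 enol oxygen on the same face; it is captured as the bridged cyclic enol ether F7, in which O-10 is bonded to the C(CH3)2 carbon of the C-3 side chain.
- The (3R) cation has no such partner, loses the C-3 proton to the isopropylidene alkene and is reprotonated from either face, so both epimers should drain into F7.
- LiOH in THF/H2O then cleaves the vinylogous ester by addition–elimination at C-10 to give 21. The main uncertainty is a competing methyl shift from the neighbouring quaternary carbon.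

## Further compounds

F1 | step 5 | racemic 3-methyl-3-(3-methylbut-2-en-1-yl)-6-(propan-2-yl)-2H-pyran-2,4(3H)-dione | CC(C)C1=CC(=O)C(C)(CC=C(C)C)C(=O)O1
F2 | step 5 | (3R)-3-methyl-3-(3-methylbut-2-en-1-yl)-6-(propan-2-yl)-2H-pyran-2,4(3H)-dione | CC(C)C1=CC(=O)[C@@](C)(CC=C(C)C)C(=O)O1
F3 | step 7 | methyl (2S)-2,6-dimethyl-2-(3-methylbut-2-en-1-yl)-3,5-dioxoheptanoate | COC(=O)[C@@](C)(CC=C(C)C)C(=O)CC(=O)C(C)C
F4 | step 7 | methyl (2S)-4-acetyl-2,6-dimethyl-2-(3-methylbut-2-en-1-yl)-3,5-dioxoheptanoate | COC(=O)[C@@](C)(CC=C(C)C)C(=O)C(C(C)=O)C(=O)C(C)C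
F5 | step 7 | (4S)-3-hydroxy-4-methyl-4-(3-methylbut-2-en-1-yl)-2-(2-methylpropanoyl)cyclohex-2-ene-1,5-dione | CC(C)C(=O)C1=C(O)[C@](C)(CC=C(C)C)C(=O)CC1=O
F6 | step 8 | (1S,3R,5S,7S)-8-hydroxy-4,4,7-trimethyl-9-(2-methylpropanoyl)-3-(prop-1-en-2-yl)tricyclo[5.3.1.0(1,5)]undec-8-ene-10,11-dione | CC(C)C(=O)C1=C(O)[C@]2(C)C[C@H]3C(C)(C)[C@@H](C(C)=C)C[C@@]3(C1=O)C2=O
F7 | step 8 | bridged cyclic enol ether of 21 (O-10 bonded to the C(CH3)2 carbon on C-3, C-8 as ketone) | CC(C)C(=O)C1=C2OC(C)(C)[C@@H]3C[C@@]2(C(=O)[C@](C)(C1=O)C4)[C@@H]4C3(C)C
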